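**Retrosynthetic overview**
1. The target is opened at both amides to a C2-symmetric cyclobutane tetra-amine and two equivalents of 2-(trichloroacetyl)pyrrole. The pyrrole rings are bought.
2. The tetra-amine comes from a trans-fused 3,6-diazabicyclo[6.2.0]decane. threo-1,2-Diphenylethylenediamine supplies both side-chain nitrogens and later leaves as bibenzyl. Imidazo[1,2-a]pyrimidines mask the 2-aminoimidazoles and are opened with hydrazine.
3. Key disconnection: both new cyclobutane C–C bonds are cut to an open-chain N,N'-bis(hetarylallyl)diamine. One sensitised intramolecular [2+2] closes the cyclobutane and the eight-membered diazocane together and sets all four stereocentres.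
4. The diene comes from double reductive amination of 3-(imidazo[1,2-a]pyrimidin-3-yl)acrolein. The enal comes from a Heck reaction of the commercial 3-bromo heterocycle with acrolein acetal.
5. Ring order: bought heteroaromatics, then cyclobutane and diazocane in the same operation, then the pyrimidine rings and the diazocane are opened again.

Assumption: all basic compounds are drawn and balanced as free bases, and the hand of the diamine tether that furnishes the drawn cyclobutane in step 3 is the one used (both enantiomers of the diamine are sold at similar cost).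

**Step 1**
Reactants: 1 3-bromoimidazo[1,2-a]pyrimidine; 2 acrolein diethyl acetal (3,3-diethoxyprop-1-ene)
Product: 4 (2E)-3-(imidazo[1,2-a]pyrimidin-3-yl)prop-2-enal, via enal diethyl acetal 3 (not isolated)
Conditions: Pd(OAc)2 (3 mol %), nBu4NOAc, K2CO3, KCl, DMF, 90 °C; then 2 M aq HCl, rt
Reagents that add atoms: water, O
Why: Heck reaction under ligand-free Jeffery-type conditions, in which carbopalladation at the terminal alkene carbon and β-hydride elimination away from the acetal C–H (favoured by the acetate/carbonate medium) give the E-alkene, and aqueous acid then hydrolyses the acetal; no stereocentre is formed.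

**Step 2**
Reactants: 4 (2E)-3-(imidazo[1,2-a]pyrimidin-3-yl)prop-2-enal (2.05 equiv); 5 threo-1,2-diphenylethane-1,2-diamine of the handedness required for step 3
Product: 7 threo-N1,N2-bis[(2E)-3-(imidazo[1,2-a]pyrimidin-3-yl)prop-2-en-1-yl]-1,2-diphenylethane-1,2-diamine, via bis-enimine 6 (not isolated)
Conditions: 4 Å MS, CH2Cl2/MeOH, rt; then NaBH4, 0 °C, 30 min
Reagents that add atoms: none
Why: Stepwise double reductive amination, in which the primary amines condense to the conjugated diimine (its diaza-Cope rearrangement needs heat), cold borohydride reduces the aldimines 1,2 much faster than it attacks the neutral azine ring or the alkenes, and the two benzylic stereocentres of 5 are carried through untouched.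

**Step 3 (key step)**
Reactants: 7 threo-N1,N2-bis[(2E)-3-(imidazo[1,2-a]pyrimidin-3-yl)prop-2-en-1-yl]-1,2-diphenylethane-1,2-diamine
Product: 8 (1R,8R,9S,10S)-9,10-di(imidazo[1,2-a]pyrimidin-3-yl)-trans-4,5-diphenyl-3,6-diazabicyclo[6.2.0]decane
Conditions: fac-Ir(ppy)3 (2 mol %), degassed MeOH (5 mM), 450 nm LEDs, 25 °C, 36 h; chromatography to remove minor diastereomers
Reagents that add atoms: none
Why: Proposed new method: triplet energy transfer from fac-Ir(ppy)3 (ET about 55–58 kcal/mol, and too weak an excited-state oxidant at about +0.3 V vs SCE to attack the secondary amines) excites one hetarylvinyl arm, which bonds to the other arm at the carbons next to CH2 to give an eight-membered-ring 1,4-diradical with two heterobenzylic centres that closes after intersystem crossing, so cyclobutane and 1,4-diazocane form in one operation while E/Z isomerisation only wastes photons and dilution suppresses intermolecular dimers; the six-atom tether enforces head-to-head regiochemistry, the stepwise closure gives the least strained all-trans array (a cis fusion needs a ring torsion near 0° that no low-energy eight-membered ring offers), and the absolute sense follows from torsion matching, because in boat-chair and crown-type eight-membered rings opposite ring bonds carry torsions of like sign, so the diamine of the appropriate hand, with equatorial phenyls (N–C–C–N about 60° in magnitude), selects the CH2–C–C–CH2 twist (about 100°) of the (1R,8R,9S,10S) cyclobutane, and any mismatched isomer is a separable diastereomer; the closest known reaction types are the Ir-sensitised intermolecular head-to-head [2+2] dimerisation of vinyl-hetarenes and styrenes and the intramolecular photodimerisation of dicinnamates of C2-symmetric chiral diols to δ-truxinates.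

**Step 4**
Reactants: 8 (1R,8R,9S,10S)-9,10-di(imidazo[1,2-a]pyrimidin-3-yl)-trans-4,5-diphenyl-3,6-diazabicyclo[6.2.0]decane
Product: 9 (1R,8R,9S,10S)-9,10-bis(2-amino-1H-imidazol-5-yl)-trans-4,5-diphenyl-3,6-diazabicyclo[6.2.0]decane
Conditions: N2H4·H2O (20 equiv), EtOH, 80 °C
Reagents that add atoms: none
Why: Hydrazinolysis of the imidazo[1,2-a]pyrimidine (addition, ring opening, ring closure), in which hydrazine adds to the electron-poor pyrimidine ring and carries off C5–C7 as pyrazole to leave the 2-aminoimidazole, while the secondary amines and the cyclobutane stereocentres (no acidifying group) are unaffected.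

**Step 5**
Reactants: 9 (1R,8R,9S,10S)-9,10-bis(2-amino-1H-imidazol-5-yl)-trans-4,5-diphenyl-3,6-diazabicyclo[6.2.0]decane
Product: 10 5,5'-[(1S,2S,3R,4R)-3,4-bis(aminomethyl)cyclobutane-1,2-diyl]bis(1H-imidazol-2-amine)
Conditions: H2 (5 bar), 20 % Pd(OH)2/C, MeOH/AcOH 4:1, 45 °C; Et2O wash; Amberlyst A-26 (OH form), MeOH
Reagents that add atoms: none
Why: Catalytic hydrogenolysis of benzylic C–N bonds with Pearlman's catalyst, in which both N–CHPh bonds are benzylic (the second still is after the ring has opened) so the bridge leaves as bibenzyl, while the N–CH2 bonds, the protonated 2-aminoimidazoles and the four cyclobutane stereocentres are not touched.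

**Step 6**
Reactants: 10 5,5'-[(1S,2S,3R,4R)-3,4-bis(aminomethyl)cyclobutane-1,2-diyl]bis(1H-imidazol-2-amine); 11 2-(trichloroacetyl)pyrrole (2.1 equiv)
Product: 12 N,N'-{[(1R,2R,3S,4S)-3,4-bis(2-amino-1H-imidazol-5-yl)cyclobutane-1,2-diyl]bis(methylene)}bis(1H-pyrrole-2-carboxamide) (target CNP0598529.1)
Conditions: DMF, 23 °C, 16 h; reversed-phase chromatography
Reagents that add atoms: none
Why: Haloform-type acyl transfer (aminolysis of a trichloromethyl ketone), in which only the two primary alkylamines are nucleophilic enough to expel CCl3−, the guanidine-like 2-aminoimidazoles and the pyrrole NH stay unacylated at room temperature, and no stereocentre is involved.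

**Compound list**
1 | 3-bromoimidazo[1,2-a]pyrimidine | Brc1cnc2ncccn12 | starting material
2 | acrolein diethyl acetal | C=CC(OCC)OCC | starting material
3 | (E)-3-(3,3-diethoxyprop-1-en-1-yl)imidazo[1,2-a]pyrimidine | CCOC(OCC)/C=C/c1cnc2ncccn12 | intermediate
4 | (2E)-3-(imidazo[1,2-a]pyrimidin-3-yl)prop-2-enal | O=C/C=C/c1cnc2ncccn12 | intermediate
5 | threo-1,2-diphenylethane-1,2-diamine (one enantiomer; structures 5–9 do not show its hand) | NC(c1ccccc1)C(N)c1ccccc1 | starting material
6 | threo-N1,N2-bis[(1E,2E)-3-(imidazo[1,2-a]pyrimidin-3-yl)prop-2-en-1-ylidene]-1,2-diphenylethane-1,2-diamine | c1cnc2ncc(/C=C/C=N/C(c3ccccc3)C(/N=C/C=C/c3cnc4ncccn34)c3ccccc3)n2c1 | intermediate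
7 | threo-N1,N2-bis[(2E)-3-(imidazo[1,2-a]pyrimidin-3-yl)prop-2-en-1-yl]-1,2-diphenylethane-1,2-diamine | c1cnc2ncc(/C=C/CNC(c3ccccc3)C(NC/C=C/c3cnc4ncccn34)c3ccccc3)n2c1 | intermediate
8 | (1R,8R,9S,10S)-9,10-di(imidazo[1,2-a]pyrimidin-3-yl)-trans-4,5-diphenyl-3,6-diazabicyclo[6.2.0]decane | c1cnc2ncc([C@H]3[C@H](CNC(c4ccccc4)C(c4ccccc4)NC5)[C@@H]5[C@@H]3c3cnc4ncccn34)n2c1 | intermediate
9 | (1R,8R,9S,10S)-9,10-bis(2-amino-1H-imidazol-5-yl)-trans-4,5-diphenyl-3,6-diazabicyclo[6.2.0]decane | Nc1ncc([C@H]2[C@H](CNC(c3ccccc3)C(c3ccccc3)NC4)[C@@H]4[C@@H]2c2cnc(N)[nH]2)[nH]1 | intermediate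
10 | 5,5'-[(1S,2S,3R,4R)-3,4-bis(aminomethyl)cyclobutane-1,2-diyl]bis(1H-imidazol-2-amine) | Nc1ncc([C@H]2[C@H](CN)[C@@H](CN)[C@@H]2c2cnc(N)[nH]2)[nH]1 | intermediate
11 | 2-(trichloroacetyl)pyrrole | O=C(c1ccc[nH]1)C(Cl)(Cl)Cl | starting material
12 | N,N'-{[(1R,2R,3S,4S)-3,4-bis(2-amino-1H-imidazol-5-yl)cyclobutane-1,2-diyl]bis(methylene)}bis(1H-pyrrole-2-carboxamide) | Nc1ncc([C@H]2[C@H](CNC(=O)c3ccc[nH]3)[C@@H](CNC(=O)c3ccc[nH]3)[C@@H]2c2cnc(N)[nH]2)[nH]1 | target

**Totals**
Total step count: 6. Longest linear sequence: 6 (1 → 4 → 7 → 8 → 9 → 10 → 12).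

**Steps most likely to fail (in this order: 3, 5, 1)**

Risk at step 3: closure of the medium ring may lose to unproductive E/Z cycling and oligomerisation, or the tether may induce weakly. The fallback gives up the tether and relies on separating diastereomers. It sets out from 4 and comes back at 10.
- Reductive amination of 4 with (S)-1-phenylethylamine (4 Å MS, then NaBH4) gives (S)-N-[(2E)-3-(imidazo[1,2-a]pyrimidin-3-yl)prop-2-en-1-yl]-1-phenylethanamine F1.
- Concentrated (0.3 M) Ir-sensitised intermolecular head-to-head dimerisation gives the all-trans dimer as two diastereomers that differ only in the chirality of the core.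
- Chromatography or salt crystallisation isolates the (1R,2R,3S,4S)-core N,N'-bis[(S)-1-phenylethyl] dimer F2.
- Hydrazine hydrate converts it into the corresponding bis(2-aminoimidazole) N,N'-bis[(S)-1-phenylethyl]diamine F3.
- Hydrogenolysis over Pd(OH)2/C removes both phenylethyl groups and delivers 10.

Risk at step 5: the polybasic substrate may poison the catalyst, the second and more hindered C–N cleavage may stall, or the doubly hetaryl-activated cyclobutane C–C bond may be hydrogenolysed. The fallback removes the bridge oxidatively. It sets out from 8 and comes back at 10, bypassing 9.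
- Pb(OAc)4 in CH2Cl2/MeOH at −20 °C cleaves the PhCH–CHPh bond of the vicinal diamine, as in a glycol cleavage.
- This gives the (1R,2R,3S,4S)-cyclobutane bis(N-benzylidene)aminomethyl compound F4.
- Hydrazine hydrate in hot EtOH then trans-iminates both benzylidene groups and opens both pyrimidine rings in the same pot, giving 10.

Risk at step 1: the azine nitrogens may slow the palladium catalyst, and β-hydride elimination towards the acetal carbon would give the saturated ethyl ester. The fallback fixes regiochemistry and geometry in the coupling partner. It sets out from 1 and comes back at 3.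
- Suzuki–Miyaura coupling of 1 with commercial (E)-3,3-diethoxyprop-1-enylboronic acid pinacol ester (Pd(dppf)Cl2, K2CO3, dioxane/water, 80 °C) gives 3.
- 3 is hydrolysed to 4 as in the main route.
- This fallback makes no compound that is missing from the list (entry F0).

**Further compounds**
F1 | step 3 | (S)-N-[(2E)-3-(imidazo[1,2-a]pyrimidin-3-yl)prop-2-en-1-yl]-1-phenylethanamine | C[C@H](NC/C=C/c1cnc2ncccn12)c1ccccc1
F2 | step 3 | (1S,1'S)-N,N'-{[(1R,2R,3S,4S)-3,4-di(imidazo[1,2-a]pyrimidin-3-yl)cyclobutane-1,2-diyl]bis(methylene)}bis(1-phenylethanamine) | c1cnc2ncc([C@H]3[C@H](CN[C@@H](C)c4ccccc4)[C@@H](CN[C@@H](C)c4ccccc4)[C@@H]3c3cnc4ncccn34)n2c1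
F3 | step 3 | 5,5'-[(1S,2S,3R,4R)-3,4-bis({[(1S)-1-phenylethyl]amino}methyl)cyclobutane-1,2-diyl]bis(1H-imidazol-2-amine) | Nc1ncc([C@H]2[C@H](CN[C@@H](C)c3ccccc3)[C@@H](CN[C@@H](C)c3ccccc3)[C@@H]2c2cnc(N)[nH]2)[nH]1
F4 | step 5 | (E,E)-N,N'-{[(1R,2R,3S,4S)-3,4-di(imidazo[1,2-a]pyrimidin-3-yl)cyclobutane-1,2-diyl]bis(methylene)}bis(1-phenylmethanimine) | c1cnc2ncc([C@H]3[C@H](C/N=C/c4ccccc4)[C@@H](C/N=C/c4ccccc4)[C@@H]3c3cnc4ncccn34)n2c1
F0 | step 1 | none | none
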